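The constants belong to no real substance, and the outcome is calculated.

**The choice.** I decided to stop following the clock and to ask where each D goes. L turns into D, E or G catches D, and E also decays to X.

    L → D (k1 = 0.0204 s⁻¹)
    E + D → E.D (k2 = 40.4 M⁻¹ s⁻¹)
    G + D → G.D (k3 = 1.81 M⁻¹ s⁻¹)
    E → X (k4 = 0.0177 s⁻¹)

| flask | L | E | G | time |
|---|---|---|---|---|
| red | 20 mM | 24.0 mM | 19.0 mM | 40 s |
| grey | 20 mM | 24.0 mM | 19.0 mM | 50 s |

* which of the two there is more of at the end, red (G.D / E.D)
* which of the two there is more of at the end, grey (G.D / E.D)
* E.D at the end, in percent of the L charged, red
* E.D at the end, in percent of the L charged, grey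

**The ratio.** Dividing the rate of E.D formation by that of G.D formation removes both time and D. What remains is the selectivity factor S = 28.2, the ratio of the two capture rates at the charges, multiplied by the fraction of E left and divided by the fraction of G left. E's fraction falls faster than G's, since 40.4 M⁻¹ s⁻¹ exceeds 1.81 M⁻¹ s⁻¹ and E decays besides. The product ratio, which sums the moments of the run, therefore starts from S and sinks below it.

**Upper extreme.** Here E stayed at its charge, so converted L split S to one. Step one converts 55.8% of L in red and 63.9% in grey. That puts E.D at 53.9% and 61.8%.

**Lower extreme.** Here E decayed while each converted L took one E at once, leaving a floor of 0.175 of its charge in red and 0.0846 in grey. Holding E there from the start gives ratios of 4.94 and 2.38, and E.D of 46.4% and 45.0%.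

**My commitment.** The ratio had to lie between the extremes, and both floors stood above one, so I expected more E.D than G.D in both flasks. Free D stands outside both yields, which could therefore fall short. I took the middle: 50.2% for red and 53.4% for grey.

**The forecast.** It named E.D for red and E.D for grey, with E.D at 49% (46% to 52%) in red and 55% (51% to 59%) in grey, reasoning that “D is trapped mostly by E”.

**The result.** E.D reached 48.8% in red and 55.1% in grey, against G.D at 3.47% and 4.73%. Grey's E ended at 13.2% of its charge, above my floor. The product ratios read 14.0 in red and 11.6 in grey, each between its floor and S.

**Second flask.** For the grey flask read at 30 s, S stays 28.2 and the floor becomes 28.2 times 0.300, or 8.46. The run gave E.D 40.4% and G.D 2.40%, a ratio of 16.8, inside those bounds.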